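Count the nucleophile.

| setting | Thursday's | Wednesday's | north-east | south-east |
|---|---|---|---|---|
| electrophile | 0.90 M | 0.90 M | 0.90 M | 0.90 M |
| nucleophile | 1.1 M | 0.96 M | 0.940 M | 1.20 M |
| protic impurity | 0.18 M | 0.18 M | 0.180 M | 0.180 M |
| remark | run made earlier | run made earlier |  |  |
| time |  |  | 50 min | 50 min |

| run | time / min | electrophile / % | product / % |
|---|---|---|---|
| Thursday's | 8.00 | 24.6 | 59.6 |
| Thursday's | 15.0 | 20.9 | 61.4 |
| Thursday's | 20.0 | 19.3 | 62.0 |
| Thursday's | 30.0 | 17.7 | 62.6 |
| Thursday's | 40.0 | 17.4 | 63.5 |
| Wednesday's | 3.00 | 41.6 | 46.6 |
| Wednesday's | 8.00 | 30.6 | 52.4 |
| Wednesday's | 15.0 | 27.3 | 54.2 |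
| Wednesday's | 25.0 | 25.1 | 54.9 |
| Wednesday's | 40.0 | 24.0 | 56.2 |

(standard deviation of a reading: 0.3 percentage points)



1. part of the electrophile that has reacted at the end, north-east
2. part of the electrophile that has reacted at the end, south-east
3. what raising the concentration of nucleophile from its lowest to its highest value here does to the part of the electrophile that has reacted (changes below 5 percentage points count as none) (no change / it falls / it rises)

Wednesday's run shows me a ladder of three rungs. After 3.00 min, product already stands at 46.6%, more than the 11.8% of electrophile unaccounted for. By 25.0 min, that gap has reached 20.0%, and the protic impurity's charge is 20.0% of the electrophile's, so I book one electrophile lost per impurity. Last comes a creep: product gains 1.3 percentage points up to 40.0 min, and at that pace the remaining electrophile needs 277 min, longer than 50 min.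

Between the two runs, the last readings give 0.469 mole of product per mole of added nucleophile, about half. I therefore charge two nucleophile per product. With i, n and e the charges of protic impurity, nucleophile and electrophile:

X = (i + n/2)/e

north-east: X = 72.2%
south-east: X = 86.7%

X, the nucleophile budget, is my estimate, for flasks with these charges of electrophile and protic impurity, of the part of the electrophile reacted when the burst ends. At 40.0 min, Wednesday's run stands 2.7 points above its budget and Thursday's 1.5 points. These are readings at 40.0 min, not at 50 min, but the creep is slow, so adding their mean, 2.1 points, I expect about 74.3% in north-east and about 88.7% in south-east.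

The forecast gives 75.3% and 86.5%, and for the trend, it rises. Its ground: “This fits either nucleophile exhaustion, at about two per product, or an equilibrium”. Its south-east value lies below mine.

The flask gives 75.6% in north-east and 88.7% in south-east: it rises, by 13 points. Both lie inside the forecast's ranges, 74% to 76.6% and 83.5% to 89%, and they stand 3.4 points and 2 points above the budgets. In north-east, the making of product had 90% of its turnover up to 50 min behind it after 5.00 min, and the quench by protic impurity had 98% of its turnover up to 50 min behind it after 25.0 min. At 50.0 min, that flask holds 55.6% product, 20.0% quenched substrate and 0.437 M protonated nucleophile, while free nucleophile, the limiting reagent, is down to 0.290% of its charge.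

    nucleophile + acid set free ⇌ protonated nucleophile, settled at all times (K = 2500 M⁻¹)
    electrophile + protic impurity → quenched substrate (k = 0.520 M⁻¹ min⁻¹)
    electrophile + nucleophile → acid set free + product (k = 0.660 M⁻¹ min⁻¹)

A neighbour of north-east, charged with 2.2 M of electrophile and otherwise the same, has a budget of 29.5%. The flask gives 33.5%.

The data were generated by integration with made-up constants; noise was put on by code.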